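**Retrosynthetic overview**

1. Target 18 comes from 17 by zinc opening of a temporary 3-bromo-2,2-dimethyldihydropyran that ties O5 of ring A (the cyclohexadienone) to its C4 prenyl group.
2. 17 comes from the C-prenylated ring B 13 and the methylidene dione 16, which is made from the free-enol-side methyl of bromopyran 11 through selenide 14; the CH2 bridge forms by conjugate addition.
3. 11 comes from the achiral trione 10 by catalytic enantioselective 6-endo bromoetherification. The route rests on this feature: C4 of ring A is stereogenic only because C2 carries the CH2–ring B arm and C6 a methyl, so in the 2,6-dimethyl compound 10 a mirror plane runs through C1 and C4 and the enol oxygens on C3 and C5, both next to the C4 prenyl group, are enantiotopic.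
4. 10 comes from methyl 2,6-dimethoxybenzoate 1: the two methyls are put on the arene, then Birch reductive prenylation (quaternary C4), isopropyl ketone, bis-allylic oxidation (C1=O) and enol ether hydrolysis.
5. Ring order: ring A carbocycle from the arene (steps 1–6), temporary pyran (step 7), ring B attached (step 10), pyran removed (step 11).

Key step: step 7

Remark: ring A compounds are written in the cross-conjugated enol tautomer of the target SMILES; they are expected to equilibrate among enol forms, which does not change the stereochemical argument.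

**Route**

Step 1
Reactants: 1 methyl 2,6-dimethoxybenzoate
Product: 2 methyl 3,5-dibromo-2,6-dimethoxybenzoate
Conditions: Br2 (2.3 equiv), AcOH, rt
Reagents that add atoms: bromine, BrBr
Why: Electrophilic aromatic bromination, in which C3 and C5 are each ortho/para to the two methoxy groups and meta to the ester, so all directing effects converge on the 3,5-dibromide and C4 stays free.

Step 2
Reactants: 2 methyl 3,5-dibromo-2,6-dimethoxybenzoate; 3 methylboronic acid
Product: 4 methyl 2,6-dimethoxy-3,5-dimethylbenzoate
Conditions: 3 (3 equiv), Pd(OAc)2 (5 mol%), SPhos (10 mol%), K3PO4, toluene/H2O, 100 °C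
Reagents that add atoms: none
Why: Double Suzuki–Miyaura coupling through zerovalent palladium places the future C2 and C6 methyls of ring A on the arene, which avoids a later C-methylation of the trione that would be expected to favour gem-dimethylation at one carbon; the doubly ortho-substituted ester should resist hydrolysis.

Step 3
Reactants: 4 methyl 2,6-dimethoxy-3,5-dimethylbenzoate; 5 1-bromo-3-methylbut-2-ene
Product: 6 methyl 2,6-dimethoxy-3,5-dimethyl-1-(3-methylbut-2-en-1-yl)cyclohexa-2,5-diene-1-carboxylate
Conditions: K (2.3 equiv), t-BuOH (1.0 equiv), NH3(l)/THF, −78 °C; then 5 (1.5 equiv), −78 °C → rt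
Reagents that add atoms: none
Why: Birch reductive alkylation, in which the benzoate radical anion is protonated at C4 (para to the ester) and the resulting ester dienolate is alkylated at C1 by the allylic bromide (SN2), giving the achiral 1,4-diene with the quaternary carbon that becomes C4 of ring A.

Step 4
Reactants: 6 methyl 2,6-dimethoxy-3,5-dimethyl-1-(3-methylbut-2-en-1-yl)cyclohexa-2,5-diene-1-carboxylate; 7 isopropyllithium
Product: 8 1-[2,6-dimethoxy-3,5-dimethyl-1-(3-methylbut-2-en-1-yl)cyclohexa-2,5-dien-1-yl]-2-methylpropan-1-one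
Conditions: 7 (1.3 equiv, pentane), THF, −78 → −40 °C; then aq. NH4Cl
Reagents that add atoms: none
Why: Addition of a branched alkyllithium to an α-quaternary ester should stop at the ketone, because the lithium hemiketal alkoxide persists at low temperature and the neopentyl-type ketone is too hindered for a second addition; the lithium reagent is preferred to the Grignard reagent to limit β-hydride reduction.

Step 5
Reactants: 8 1-[2,6-dimethoxy-3,5-dimethyl-1-(3-methylbut-2-en-1-yl)cyclohexa-2,5-dien-1-yl]-2-methylpropan-1-one
Product: 9 3,5-dimethoxy-2,6-dimethyl-4-(3-methylbut-2-en-1-yl)-4-(2-methylpropanoyl)cyclohexa-2,5-dien-1-one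
Conditions: anhydrous t-BuOOH (4 equiv), pyridinium dichromate (C5H5NH)2Cr2O7 (20 mol%), Celite, PhH, rt
Reagents that add atoms: tert-butyl hydroperoxide, CC(C)(C)OO
Why: Bis-allylic oxidation by tert-butyl hydroperoxide mediated by hexavalent chromium, the usual way from Birch-derived 1,4-cyclohexadienes to 4,4-disubstituted cyclohexa-2,5-dienones, in which peroxy radicals take the doubly allylic ring hydrogen in preference to the stronger prenyl C–H bonds and the quaternary carbon blocks aromatisation.

Step 6
Reactants: 9 3,5-dimethoxy-2,6-dimethyl-4-(3-methylbut-2-en-1-yl)-4-(2-methylpropanoyl)cyclohexa-2,5-dien-1-one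
Product: 10 3,5-dihydroxy-2,6-dimethyl-4-(3-methylbut-2-en-1-yl)-4-(2-methylpropanoyl)cyclohexa-2,5-dien-1-one
Conditions: 2 M aq. HCl, THF, 40 °C
Reagents that add atoms: water, O
Why: Acid hydrolysis of the two vinylogous methyl esters (conjugate addition of water, loss of methanol) should give the mirror-symmetric bis-enol, and dilute acid at moderate temperature is chosen to avoid hydroalkoxylation of the prenyl group and deacylation.

Step 7
Reactants: 10 3,5-dihydroxy-2,6-dimethyl-4-(3-methylbut-2-en-1-yl)-4-(2-methylpropanoyl)cyclohexa-2,5-dien-1-one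
Product: 11 (3S,4aR)-3-bromo-5-hydroxy-2,2,6,8-tetramethyl-4a-(2-methylpropanoyl)-2,3,4,4a-tetrahydro-7H-chromen-7-one
Conditions: N-bromosuccinimide (1.05 equiv), quinine- or quinidine-derived 9-O-(N-arylthiocarbamate) catalyst (10 mol%; aryl group and alkaloid series chosen to give the (3S,4aR) enantiomer), CHCl3/toluene, −78 °C
Reagents that add atoms: N-bromosuccinimide, O=C1CCC(=O)N1Br
Why: The quinuclidine nitrogen of the catalyst takes the proton of the vinylogous acid 10 and holds the dienolate as an ion pair while the thiocarbamate sulfur passes Br+ from the N-bromoimide to one face of the prenyl alkene, and an enol oxygen then opens the bromonium ion anti at the dimethyl-substituted carbon. The closest known reaction type is the amino-thiocarbamate-catalysed enantioselective bromolactonisation and bromoetherification of alkenoic acids and of alkenyl 1,3-dicarbonyl enols, used here to desymmetrise a prochiral quaternary carbon. The dihydropyran closes 6-endo with respect to the alkene (Markovnikov opening at CMe2, one C–O and one C–Br bond formed) and not 5-exo, because the gem-dimethyl terminus carries the positive charge. C3 is set by the alkene face that the catalyst selects and C4a by which enantiotopic oxygen closes; the two are linked by a chair transition state in which bromine is equatorial and the ring-fusion isobutyryl group is forced axial by the planar ring A, so each alkene face is served by one oxygen only. The step needs selection between the enantiotopic oxygens on C3 and C5, which the mirror symmetry of 10 and the chair reduce to face selection at a single alkene, and it needs the uncatalysed pathway to stay slow, which low temperature and the lability of any C-bromide formed at C2 or C6 (a 2-bromo-2-methyl-1,3-dione that hands Br+ on) should secure. Since C3 is removed in step 11, only the choice of oxygen matters for the configuration of the target.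

Step 8
Reactants: 12 1-(2,4,6-trihydroxyphenyl)-2-methylpropan-1-one; 5 1-bromo-3-methylbut-2-ene
Product: 13 1-[2,4,6-trihydroxy-3-(3-methylbut-2-en-1-yl)phenyl]-2-methylpropan-1-one
Conditions: 5 (1.0 equiv), 10% aq. KOH, 0 °C → rt
Reagents that add atoms: none
Why: Base-mediated C-prenylation of an acylphloroglucinol (ambident phenolate, SN2 at the allylic bromide), where one equivalent of bromide should favour the mono-C-prenyl product, to be separated from bis-prenylated material.

Step 9
Reactants: 11 (3S,4aR)-3-bromo-5-hydroxy-2,2,6,8-tetramethyl-4a-(2-methylpropanoyl)-2,3,4,4a-tetrahydro-7H-chromen-7-one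
Product: 14 (3S,4aR)-3-bromo-2,2,6,8-tetramethyl-4a-(2-methylpropanoyl)-6-(phenylselanyl)-3,4-dihydro-2H-chromene-5,7(4aH,6H)-dione (mixture of C6 epimers)
Conditions: PhSeCl (1.1 equiv), pyridine (1.2 equiv), CH2Cl2, 0 °C
Reagents that add atoms: benzeneselenenyl chloride, Cl[Se]c1ccccc1
Why: α-Selenenylation of a 1,3-dicarbonyl enol, possible only at C6 because the other half is tied as a vinylogous ester and the prenyl alkene is masked in the pyran (so no selenoetherification can occur); the new C6 centre forms without control and both epimers converge in step 10.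

Step 10
Reactants: 14 (3S,4aR)-3-bromo-2,2,6,8-tetramethyl-4a-(2-methylpropanoyl)-6-(phenylselanyl)-3,4-dihydro-2H-chromene-5,7(4aH,6H)-dione; 13 1-[2,4,6-trihydroxy-3-(3-methylbut-2-en-1-yl)phenyl]-2-methylpropan-1-one
Product: 17 (3S,4aR)-3-bromo-5-hydroxy-2,2,8-trimethyl-4a-(2-methylpropanoyl)-6-{[2,4,6-trihydroxy-3-(3-methylbut-2-en-1-yl)-5-(2-methylpropanoyl)phenyl]methyl}-2,3,4,4a-tetrahydro-7H-chromen-7-one, via selenoxide 15 (not isolated), via methylidene dione 16 (not isolated)
Conditions: mCPBA (1.0 equiv), CH2Cl2, −78 °C; then 13 (1.3 equiv), i-Pr2NH (3 equiv), −78 → 0 °C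
Reagents that add atoms: none
Why: Selenoxide syn-elimination can only take a hydrogen from the C6 methyl (C5 and C7 are carbonyls) and so gives the 6-methylidene-5,7-dione, which the single free ring position of the ring B phenolate attacks in a Michael/Friedel–Crafts alkylation of the kind used to join acylphloroglucinols to alkylidene triketones; the peracid is consumed before 13 is added, the amine buffers the acid and restrains selenenic acid, the C6 centre is erased and C4a is untouched.

Step 11
Reactants: 17 (3S,4aR)-3-bromo-5-hydroxy-2,2,8-trimethyl-4a-(2-methylpropanoyl)-6-{[2,4,6-trihydroxy-3-(3-methylbut-2-en-1-yl)-5-(2-methylpropanoyl)phenyl]methyl}-2,3,4,4a-tetrahydro-7H-chromen-7-one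
Product: 18 (4S)-3,5-dihydroxy-6-methyl-4-(3-methylbut-2-en-1-yl)-4-(2-methylpropanoyl)-2-{[2,4,6-trihydroxy-3-(3-methylbut-2-en-1-yl)-5-(2-methylpropanoyl)phenyl]methyl}cyclohexa-2,5-dien-1-one (CNP0191741.1)
Conditions: activated Zn dust, AcOH/THF, rt
Reagents that add atoms: none
Why: Zinc-mediated reductive β-elimination of a β-bromo ether (Boord-type), in which insertion into the C3–Br bond expels the vinylogous carboxylate oxygen and returns the prenyl alkene and the ring A enol while the C3 centre disappears; the quaternary centre is untouched, and its descriptor changes from 4aR to 4S only because the CIP priorities change.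

**Compound list**

1 | methyl 2,6-dimethoxybenzoate | COC(=O)c1c(OC)cccc1OC | starting material
2 | methyl 3,5-dibromo-2,6-dimethoxybenzoate | COC(=O)c1c(OC)c(Br)cc(Br)c1OC | intermediate
3 | methylboronic acid | CB(O)O | starting material
4 | methyl 2,6-dimethoxy-3,5-dimethylbenzoate | COC(=O)c1c(OC)c(C)cc(C)c1OC | intermediate
5 | 1-bromo-3-methylbut-2-ene (prenyl bromide) | CC(C)=CCBr | starting material
6 | methyl 2,6-dimethoxy-3,5-dimethyl-1-(3-methylbut-2-en-1-yl)cyclohexa-2,5-diene-1-carboxylate | COC(=O)C1(CC=C(C)C)C(OC)=C(C)CC(C)=C1OC | intermediate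
7 | isopropyllithium | [Li]C(C)C | starting material
8 | 1-[2,6-dimethoxy-3,5-dimethyl-1-(3-methylbut-2-en-1-yl)cyclohexa-2,5-dien-1-yl]-2-methylpropan-1-one | CC(C)C(=O)C1(CC=C(C)C)C(OC)=C(C)CC(C)=C1OC | intermediate
9 | 3,5-dimethoxy-2,6-dimethyl-4-(3-methylbut-2-en-1-yl)-4-(2-methylpropanoyl)cyclohexa-2,5-dien-1-one | CC(C)C(=O)C1(CC=C(C)C)C(OC)=C(C)C(=O)C(C)=C1OC | intermediate
10 | 3,5-dihydroxy-2,6-dimethyl-4-(3-methylbut-2-en-1-yl)-4-(2-methylpropanoyl)cyclohexa-2,5-dien-1-one (achiral) | O=C1C(C)=C(O)C(CC=C(C)C)(C(=O)C(C)C)C(O)=C1C | intermediate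
11 | (3S,4aR)-3-bromo-5-hydroxy-2,2,6,8-tetramethyl-4a-(2-methylpropanoyl)-2,3,4,4a-tetrahydro-7H-chromen-7-one (chromene C4a, C5, C6, C7, C8, C8a are ring A C4, C3, C2, C1, C6, C5; Br trans to the isobutyryl group) | O=C1C(C)=C(O)[C@]2(C(=O)C(C)C)C[C@H](Br)C(C)(C)OC2=C1C | intermediate
12 | 1-(2,4,6-trihydroxyphenyl)-2-methylpropan-1-one | CC(C)C(=O)c1c(O)cc(O)cc1O | starting material
13 | 1-[2,4,6-trihydroxy-3-(3-methylbut-2-en-1-yl)phenyl]-2-methylpropan-1-one | CC(C)=CCc1c(O)cc(O)c(C(=O)C(C)C)c1O | intermediate
14 | (3S,4aR)-3-bromo-2,2,6,8-tetramethyl-4a-(2-methylpropanoyl)-6-(phenylselanyl)-3,4-dihydro-2H-chromene-5,7(4aH,6H)-dione, mixture of C6 epimers | O=C1C(C)([Se]c3ccccc3)C(=O)[C@]2(C(=O)C(C)C)C[C@H](Br)C(C)(C)OC2=C1C | intermediate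
15 | selenoxide of 14 (6-benzeneseleninyl compound, C6 and Se unspecified) | O=C1C(C)([Se](=O)c3ccccc3)C(=O)[C@]2(C(=O)C(C)C)C[C@H](Br)C(C)(C)OC2=C1C | intermediate
16 | (3S,4aR)-3-bromo-2,2,8-trimethyl-6-methylidene-4a-(2-methylpropanoyl)-3,4-dihydro-2H-chromene-5,7(4aH,6H)-dione | O=C1C(=C)C(=O)[C@]2(C(=O)C(C)C)C[C@H](Br)C(C)(C)OC2=C1C | intermediate
17 | (3S,4aR)-3-bromo-5-hydroxy-2,2,8-trimethyl-4a-(2-methylpropanoyl)-6-{[2,4,6-trihydroxy-3-(3-methylbut-2-en-1-yl)-5-(2-methylpropanoyl)phenyl]methyl}-2,3,4,4a-tetrahydro-7H-chromen-7-one | O=C1C(Cc3c(O)c(CC=C(C)C)c(O)c(C(=O)C(C)C)c3O)=C(O)[C@]2(C(=O)C(C)C)C[C@H](Br)C(C)(C)OC2=C1C | intermediate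
18 | (4S)-3,5-dihydroxy-6-methyl-4-(3-methylbut-2-en-1-yl)-4-(2-methylpropanoyl)-2-{[2,4,6-trihydroxy-3-(3-methylbut-2-en-1-yl)-5-(2-methylpropanoyl)phenyl]methyl}cyclohexa-2,5-dien-1-one | CC(C)=CCc1c(O)c(CC2=C(O)[C@@](CC=C(C)C)(C(=O)C(C)C)C(O)=C(C)C2=O)c(O)c(C(=O)C(C)C)c1O | target

**Step count**

Total: 11 steps. Longest linear sequence: 10 steps (steps 1–7, 9, 10, 11); step 8 is a one-step branch.

**Steps most likely to fail**

Step 7. The risk is incomplete discrimination between the two enantiotopic enol oxygens, through a racemic background bromination or leakage through a boat transition state; 5-exo closure may also compete. Acid could reverse the bromoetherification later and scramble C4a, so 11, 14 and 17 are to be kept away from strong acid. Fallback: setting out from 10, cyclisation with N-bromosuccinimide alone (CH2Cl2, −78 °C) should give the racemic bromopyran F1. It would be resolved by preparative chromatography on a chiral stationary phase, and the (3S,4aR) enantiomer rejoins the route at 11. The unwanted enantiomer can be returned to achiral 10 with zinc and recycled, since opening the ring removes all stereochemistry.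

Step 10. The risk is attack of electrophilic selenium by-products on the prenyl group or the free ring position of 13, and self-condensation of the methylidene dione before it is captured. Fallback: setting out from 14, oxidation with mCPBA at −78 °C followed by excess dimethylamine in THF should give the isolable Mannich base F2, the amine taking up both the methylidene dione and the selenenic acid. Heating F2 with 13 in dioxane at 80 °C (amine elimination, then conjugate addition of the phloroglucinol) would form the bridge without selenium present and comes back to the route at 17.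

Step 4. The risk is β-hydride reduction or deprotonation competing with clean single addition to the hindered ester. Fallback: setting out from 6, reduction with LiAlH4 (THF, 0 °C) should give the primary alcohol F3. Dess–Martin oxidation buffered with NaHCO3 would give the aldehyde F4, isopropylmagnesium chloride (THF, −78 °C) the racemic carbinol F5, and a second Dess–Martin oxidation comes back to the route at 8.

**Further compounds**

F1 | step 7 | racemic 3-bromo-5-hydroxy-2,2,6,8-tetramethyl-4a-(2-methylpropanoyl)-2,3,4,4a-tetrahydro-7H-chromen-7-one (3S,4aR and 3R,4aS) | O=C1C(C)=C(O)[C@]2(C(=O)C(C)C)C[C@H](Br)C(C)(C)OC2=C1C.O=C1C(C)=C(O)[C@@]2(C(=O)C(C)C)C[C@@H](Br)C(C)(C)OC2=C1C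
F2 | step 10 | (3S,4aR)-3-bromo-6-[(dimethylamino)methyl]-5-hydroxy-2,2,8-trimethyl-4a-(2-methylpropanoyl)-2,3,4,4a-tetrahydro-7H-chromen-7-one | O=C1C(CN(C)C)=C(O)[C@]2(C(=O)C(C)C)C[C@H](Br)C(C)(C)OC2=C1C
F3 | step 4 | [2,6-dimethoxy-3,5-dimethyl-1-(3-methylbut-2-en-1-yl)cyclohexa-2,5-dien-1-yl]methanol | OCC1(CC=C(C)C)C(OC)=C(C)CC(C)=C1OC
F4 | step 4 | 2,6-dimethoxy-3,5-dimethyl-1-(3-methylbut-2-en-1-yl)cyclohexa-2,5-diene-1-carbaldehyde | O=CC1(CC=C(C)C)C(OC)=C(C)CC(C)=C1OC
F5 | step 4 | 1-[2,6-dimethoxy-3,5-dimethyl-1-(3-methylbut-2-en-1-yl)cyclohexa-2,5-dien-1-yl]-2-methylpropan-1-ol (racemic) | CC(C)C(O)C1(CC=C(C)C)C(OC)=C(C)CC(C)=C1OC
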